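In this scheme, apart from the small amount held on the catalyst, starting material left, target and side product add up to what has been fed, since one side product carries two units of starting material. Tuesday's run sums to 102 % at 120 s. The question is how far the flask has gone by the asked time.

| setting | Tuesday's | flask |
|---|---|---|
| starting material | 0.25 M (fed, over 80 s) | 0.25 M (fed, over 80 s) |
| second substrate | 0.50 equiv | 0.500 equiv |
| coupling partner | 2.4 equiv | 1.20 equiv |
| free catalyst | 0.2 mol% | 0.2 mol% |
| remark | run made earlier |  |
| time |  | 6.0 min |

Tuesday's run (percent of the starting material charged)

| time / s | starting material / % | target / % | side product / % |
|---|---|---|---|
| 10.0 | 10.3 | 0 | 0 |
| 25.0 | 26.4 | 6.3 | 2.2 |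
| 50.0 | 49.6 | 12.4 | 1.3 |
| 80.0 | 73.8 | 26.4 | 0.6 |
| 120 | 55.5 | 41.8 | 4.2 |

(standard deviation of a reading: 1 percentage point)

- in percentages every species weighs as the starting material in it: one side product counts as two
- what was read earlier has a scatter of 1 percentage point, one standard deviation
- candidate steps: second substrate + free catalyst <-> catalyst intermediate B; coupling partner + catalyst intermediate B -> free catalyst + second product; starting material + free catalyst <-> catalyst intermediate A; starting material + target -> side product; 2 second substrate -> homo dimer; coupling partner + catalyst intermediate A -> free catalyst + target
- the reaction counts as stopped when no species that holds the starting material changes by six tenths of a point or more over the second half of the time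
- percentages count the whole charge, also what has not yet gone in

- at 6.0 min, what has stopped the reaction, if anything has (it is still moving / no working catalyst is left / forward and back rates have come level / the coupling partner has run out first / all of the starting material has reacted)
- conversion of starting material at 6.0 min
- amount of target at 6.0 min, in percent of the starting material charged
- amount of side product at 6.0 min, in percent of the starting material charged

Each target takes one coupling partner and each side product destroys one target, and in percentages a side product counts double, so target plus half the side product counts the turnovers that made target. On Tuesday this count rose by 31 percentage points between 50.0 s and 120 s, with about 0.529 M of coupling partner present. The reading gives the partner decay constant, the turnover rate divided by the coupling partner present, a pseudo-first-order constant of 0.125 min⁻¹.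

The settings then act by hand as follows. In this reckoning the constant follows the catalyst concentration, and the loading and the starting material charge are both as on Tuesday, so it carries over unchanged. Coupling partner is cut to half of Tuesday's, which scales the count in proportion. Second substrate and the feed time stay as they were. With the feed ignored and the decay counted from the start, the count at 6.0 min is the partner charge times one minus the exponential decay, or 63.3 %. It gains 26 points over the second half of the time, so this reckoning has the flask still moving.

The forecast, on the ground “That rate should scale with coupling partner”, answers it is still moving, with conversion 64 %, target 46 % and side product 18 %, a count of 55.0 %, lower than the count above.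

The flask's answer is it is still moving, with conversion 71.8 %, target 55.6 % and side product 16.0 %.

    second substrate + free catalyst ⇌ catalyst intermediate B (K = 15.0 M⁻¹, k = 830 M⁻¹ min⁻¹)
    coupling partner + catalyst intermediate B → free catalyst + second product (k = 150 M⁻¹ min⁻¹)
    starting material + free catalyst ⇌ catalyst intermediate A (K = 180 M⁻¹, k = 4500 M⁻¹ min⁻¹)
    starting material + target → side product (k = 0.350 M⁻¹ min⁻¹)
    2 second substrate → homo dimer (k = 0.840 M⁻¹ min⁻¹)
    coupling partner + catalyst intermediate A → free catalyst + target (k = 350 M⁻¹ min⁻¹)

The flask's count is 63.6 %, against 63.3 % reckoned. The neighbouring flask at 0.15 M of starting material holds the same equivalents and loading, so its catalyst concentration falls with the charge, and in this reckoning its constant falls with it, to 0.0750 min⁻¹. The count reckoned for it is 43.5 %. That flask gives target 40.6 % and side product 8.87 %, a count of 45.0 %, with 60 % of its coupling partner left.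

The numbers in the tables stem from a simulated flask with constants of no real substance, and the scatter is random.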